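**Assumption:** but-3-en-1-ylmagnesium bromide (2) and tert-butyl 2-(bromomethyl)prop-2-enoate (6) are bought as such; the tert-butyl group of 6 is the protecting group of the C12 acid and is removed in the last step.

**Retrosynthetic overview** (eudesmane numbering: C10 quaternary, C5 ring-fusion CH, C7 carries the acrylate, C15 = CH2O)
1. Target ⇒ tert-butyl ester 18 ⇒ allylic alcohol 13 + (Z)-4-hydroxycinnamic acid 17 (Mitsunobu). 17 comes from 4-iodophenol and propiolic acid by coupling and cis-semihydrogenation.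
2. 13 ⇒ enol triflate of the trans-decalone 10: C15 by Stille hydroxymethylation, C3=C4 from the kinetic enolate.
3. Key step: 10 ⇒ monocyclic bromo-enone 9. The C6–C7 bond forms by cyclisation of an ester-bearing allyl radical onto the exocyclic enone; this sets C7 and C5.
4. 9 ⇒ cross-metathesis of 5 with 6, then dehydration. 5 ⇒ 3-methylcyclohexenone by copper-catalysed asymmetric conjugate addition and formaldehyde trapping (sets C10).
5. Ring order: ring A is present from the start; ring B is closed by the radical step.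

**Step 1**
Reactants: 1 3-methylcyclohex-2-en-1-one; 2 but-3-en-1-ylmagnesium bromide; 3 formaldehyde (monomer from cracked paraformaldehyde)
Product: 5 (3R)-3-(but-3-en-1-yl)-2-(hydroxymethyl)-3-methylcyclohexan-1-one (both C2 epimers), via bromomagnesium enolate 4 (not isolated)
Conditions: Cu(OTf)2 (3 mol%), C2-symmetric chiral imidazolinium chloride (NHC precursor, 4 mol%, enantiomer giving 3R), Et2O, 0 °C; then CH2O (gas), THF, −40 °C; aq NH4Cl
Reagents that add atoms: none
Why: Copper/NHC-catalysed asymmetric conjugate addition of the Grignard reagent sets the C10 quaternary centre under ligand control (about 90–96% ee, raised by crystallising 10 or 13), and the regiodefined magnesium enolate is hydroxymethylated by an aldol reaction with formaldehyde; the C2 epimers are irrelevant because this carbon becomes sp2 in step 3.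

**Step 2**
Reactants: 5; 6 tert-butyl 2-(bromomethyl)prop-2-enoate (4 equiv)
Product: 7 tert-butyl (2Z)-2-(bromomethyl)-5-[(1R)-2-(hydroxymethyl)-1-methyl-3-oxocyclohexyl]pent-2-enoate
Conditions: RuCl2(H2IMes)(=CH-C6H4-2-OiPr) (second-generation Hoveyda–Grubbs catalyst, 5 mol%), CH2Cl2, 40 °C
Reagents that add atoms: none
Why: Olefin cross-metathesis of the monosubstituted alkene with the 1,1-disubstituted acrylate gives the thermodynamically preferred trisubstituted enoate (ester trans to the chain); it is run before the exocyclic enone exists so that ring-closing metathesis onto that enone cannot compete.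

**Step 3**
Reactants: 7
Product: 9 tert-butyl (2Z)-2-(bromomethyl)-5-[(1R)-1-methyl-2-methylidene-3-oxocyclohexyl]pent-2-enoate, via mesylate 8 (not isolated)
Conditions: Ms2O, i-Pr2NEt, CH2Cl2, −10 °C to rt
Reagents that add atoms: none
Why: Mesylation of the β-hydroxy ketone and E1cB elimination give the exocyclic enone; the hindered amine does not alkylate the allylic bromide at this temperature.

**Step 4 (key step)**
Reactants: 9
Product: 10 tert-butyl 2-[(2R,4aR,8aR)-4a-methyl-8-oxodecahydronaphthalen-2-yl]prop-2-enoate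
Conditions: Bu3SnH (1.15 equiv) and AIBN (0.15 equiv) added over 8 h, PhH (0.005 M), 80 °C; aq KF
Reagents that add atoms: none
Why: Tin-hydride Giese-type radical cyclisation: Bu3Sn• abstracts the allylic bromine, and the 2-(alkoxycarbonyl)allyl radical adds through C7 to the enone methylene (6-endo, the only six-ring mode), so the α-methylene ester reappears intact. A chair transition state with the angular methyl axial and the side chain equatorial sets C7, and the α-keto radical at C5 takes hydrogen axially, anti to the methyl, to give the trans ring fusion.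

**Step 5**
Reactants: 10
Product: 12 tert-butyl 2-[(2R,4aS,8aR)-4a-methyl-8-{[(trifluoromethyl)sulfonyl]oxy}-1,2,3,4,4a,5,6,8a-octahydronaphthalen-2-yl]prop-2-enoate, via potassium enolate 11 (not isolated)
Conditions: KN(SiMe3)2 (1.05 equiv), THF, −78 °C; PhNTf2, −78 to 0 °C
Reagents that add atoms: N-phenylbis(trifluoromethanesulfonimide), O=S(=O)(N(c1ccccc1)S(=O)(=O)C(F)(F)F)C(F)(F)F
Why: Kinetic deprotonation by the bulky amide at the CH2 (C3) rather than the ring-fusion CH gives the less substituted enolate, which is trapped on oxygen (enol triflate formation); C5 is not touched and the acrylate ester is inert at −78 °C.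

**Step 6**
Reactants: 12
Product: 13 tert-butyl 2-[(2R,4aR,8aR)-8-(hydroxymethyl)-4a-methyl-1,2,3,4,4a,5,6,8a-octahydronaphthalen-2-yl]prop-2-enoate
Conditions: Bu3SnCH2OH (1.5 equiv), Pd(PPh3)4 (5 mol%), LiCl (3 equiv), 1,4-dioxane, 100 °C
Reagents that add atoms: (tributylstannyl)methanol, CCCC[Sn](CO)(CCCC)CCCC
Why: Stille coupling of the alkenyl triflate with the hydroxymethyl stannane (LiCl assists the triflate) places C15 with its oxygen on C4 and fixes the C3=C4 double bond; no stereocentre is affected.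

**Step 7**
Reactants: 14 4-iodophenol; 15 propiolic acid
Product: 16 3-(4-hydroxyphenyl)prop-2-ynoic acid
Conditions: PdCl2(PPh3)2 (5 mol%), 1,4-bis(diphenylphosphino)butane (10 mol%), DBU (3 equiv), DMSO, 50 °C
Reagents that add atoms: none
Why: Copper-free Sonogashira coupling of the aryl iodide with propiolic acid; the carboxyl group is kept at 50 °C because decarboxylation needs much higher temperature.

**Step 8**
Reactants: 16
Product: 17 (2Z)-3-(4-hydroxyphenyl)prop-2-enoic acid
Conditions: H2 (1 atm), Pd on CaCO3 poisoned with Pb(OAc)2 (Lindlar catalyst), quinoline, EtOAc, rt, dark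
Reagents that add atoms: none
Why: Lindlar semihydrogenation adds H2 syn to the alkyne and stops at the Z alkene.

**Step 9**
Reactants: 13; 17 (1.5 equiv)
Product: 18 tert-butyl 2-[(2R,4aR,8aR)-8-({[(2Z)-3-(4-hydroxyphenyl)prop-2-enoyl]oxy}methyl)-4a-methyl-1,2,3,4,4a,5,6,8a-octahydronaphthalen-2-yl]prop-2-enoate
Conditions: PPh3, DIAD, THF, 0 °C to rt, dark
Reagents that add atoms: none
Why: Mitsunobu esterification: the carboxylic acid (pKa about 4), not the phenol (pKa about 9), is the pronucleophile and displaces the activated primary allylic oxygen by SN2; the neutral conditions preserve the Z alkene.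

**Step 10**
Reactants: 18
Product: 19 2-[(2R,4aR,8aR)-8-({[(2Z)-3-(4-hydroxyphenyl)prop-2-enoyl]oxy}methyl)-4a-methyl-1,2,3,4,4a,5,6,8a-octahydronaphthalen-2-yl]prop-2-enoic acid (target)
Conditions: CF3CO2H/CH2Cl2 (1:4), 0 °C, dark
Reagents that add atoms: none
Why: Acidolysis of the tert-butyl ester (E1 loss of isobutene) frees the acid, while the primary allylic ester, the Z enoate and the deactivated phenol survive short exposure at 0 °C.

**Compound list**
1 | 3-methylcyclohex-2-en-1-one | CC1=CC(=O)CCC1 | starting material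
2 | but-3-en-1-ylmagnesium bromide | C=CCC[Mg]Br | starting material
3 | formaldehyde | C=O | starting material
4 | bromomagnesium (3R)-3-(but-3-en-1-yl)-3-methylcyclohex-1-en-1-olate | Br[Mg]OC1=C[C@@](C)(CCC=C)CCC1 | intermediate
5 | (3R)-3-(but-3-en-1-yl)-2-(hydroxymethyl)-3-methylcyclohexan-1-one (C2 epimers) | O=C1CCC[C@](C)(CCC=C)C1CO | intermediate
6 | tert-butyl 2-(bromomethyl)prop-2-enoate | C=C(CBr)C(=O)OC(C)(C)C | starting material
7 | tert-butyl (2Z)-2-(bromomethyl)-5-[(1R)-2-(hydroxymethyl)-1-methyl-3-oxocyclohexyl]pent-2-enoate | O=C1CCC[C@](C)(CC/C=C(\CBr)C(=O)OC(C)(C)C)C1CO | intermediate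
8 | tert-butyl (2Z)-2-(bromomethyl)-5-{(1R)-2-[(methanesulfonyloxy)methyl]-1-methyl-3-oxocyclohexyl}pent-2-enoate | O=C1CCC[C@](C)(CC/C=C(\CBr)C(=O)OC(C)(C)C)C1COS(C)(=O)=O | intermediate
9 | tert-butyl (2Z)-2-(bromomethyl)-5-[(1R)-1-methyl-2-methylidene-3-oxocyclohexyl]pent-2-enoate | C=C1C(=O)CCC[C@]1(C)CC/C=C(\CBr)C(=O)OC(C)(C)C | intermediate
10 | tert-butyl 2-[(2R,4aR,8aR)-4a-methyl-8-oxodecahydronaphthalen-2-yl]prop-2-enoate | C=C(C(=O)OC(C)(C)C)[C@@H]1CC[C@@]2(C)CCCC(=O)[C@@H]2C1 | intermediate
11 | potassium enolate of 10: tert-butyl 2-[(2R,4aS,8aR)-4a-methyl-8-(potassiooxy)-1,2,3,4,4a,5,6,8a-octahydronaphthalen-2-yl]prop-2-enoate | C=C(C(=O)OC(C)(C)C)[C@@H]1CC[C@@]2(C)CCC=C(O[K])[C@@H]2C1 | intermediate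
12 | tert-butyl 2-[(2R,4aS,8aR)-4a-methyl-8-{[(trifluoromethyl)sulfonyl]oxy}-1,2,3,4,4a,5,6,8a-octahydronaphthalen-2-yl]prop-2-enoate | C=C(C(=O)OC(C)(C)C)[C@@H]1CC[C@@]2(C)CCC=C(OS(=O)(=O)C(F)(F)F)[C@@H]2C1 | intermediate
13 | tert-butyl 2-[(2R,4aR,8aR)-8-(hydroxymethyl)-4a-methyl-1,2,3,4,4a,5,6,8a-octahydronaphthalen-2-yl]prop-2-enoate | C=C(C(=O)OC(C)(C)C)[C@@H]1CC[C@@]2(C)CCC=C(CO)[C@@H]2C1 | intermediate
14 | 4-iodophenol | Oc1ccc(I)cc1 | starting material
15 | propiolic acid | C#CC(=O)O | starting material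
16 | 3-(4-hydroxyphenyl)prop-2-ynoic acid | OC(=O)C#Cc1ccc(O)cc1 | intermediate
17 | (2Z)-3-(4-hydroxyphenyl)prop-2-enoic acid | OC(=O)/C=C\c1ccc(O)cc1 | intermediate
18 | tert-butyl 2-[(2R,4aR,8aR)-8-({[(2Z)-3-(4-hydroxyphenyl)prop-2-enoyl]oxy}methyl)-4a-methyl-1,2,3,4,4a,5,6,8a-octahydronaphthalen-2-yl]prop-2-enoate | C=C(C(=O)OC(C)(C)C)[C@@H]1CC[C@@]2(C)CCC=C(COC(=O)/C=C\c3ccc(O)cc3)[C@@H]2C1 | intermediate
19 | 2-[(2R,4aR,8aR)-8-({[(2Z)-3-(4-hydroxyphenyl)prop-2-enoyl]oxy}methyl)-4a-methyl-1,2,3,4,4a,5,6,8a-octahydronaphthalen-2-yl]prop-2-enoic acid | C=C(C(=O)O)[C@@H]1CC[C@@]2(C)CCC=C(COC(=O)/C=C\c3ccc(O)cc3)[C@@H]2C1 | target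

**Total step count:** 10
**Longest linear sequence:** 8 (steps 1–6, 9, 10)

**Three steps most likely to fail**

Step 4 (key radical cyclisation). The stabilised allyl radical may be reduced before it cyclises, or C7/C5 epimers may form. A C5 epimer can be equilibrated with DBU because C5 is α to the ketone, although the preference for the trans-fused ketone is estimated at only about 1 kcal/mol (roughly 5:1), so the epimers may need separating. The fallback sets out from 9: treatment with KOAc in DMF exchanges bromide for acetate and gives tert-butyl (2E)-2-[(acetyloxy)methyl]-5-[(1R)-1-methyl-2-methylidene-3-oxocyclohexyl]pent-2-enoate F1. Reduction of F1 with SmI2 (divalent samarium, 2.2 equiv) with HMPA and t-BuOH in THF at −78 °C turns the enone into its radical anion, whose C6 attacks C7 in a 6-exo reductive cyclisation. The samarium ester enolate then expels acetate to restore the α-methylene ester, and protonation at C5 brings the route back at 10.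

Step 2 (cross-metathesis to a trisubstituted allylic bromide). Conversion may be low, or the allylic bromide may degrade the catalyst. The fallback sets out from 5: ozonolysis (O3, CH2Cl2, −78 °C; Me2S) gives 3-[(1R)-2-(hydroxymethyl)-1-methyl-3-oxocyclohexyl]propanal F2. A Morita–Baylis–Hillman reaction of F2 with tert-butyl acrylate (DABCO, neat) gives tert-butyl 3-hydroxy-5-[(1R)-2-(hydroxymethyl)-1-methyl-3-oxocyclohexyl]-2-methylidenepentanoate F3. PBr3 in Et2O converts the allylic alcohol with 1,3-transposition and the primary alcohol into bromides, giving tert-butyl (2Z)-2-(bromomethyl)-5-[(1R)-2-(bromomethyl)-1-methyl-3-oxocyclohexyl]pent-2-enoate F4. i-Pr2NEt eliminates HBr from the β-bromo ketone of F4, so the route comes back at 9 (steps 2 and 3 are bypassed).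

Step 1 (formaldehyde trapping of the hindered magnesium enolate). Formaldehyde may polymerise or add twice. The fallback sets out from the enolate 4: quenching with Me3SiCl gives {[(3R)-3-(but-3-en-1-yl)-3-methylcyclohex-1-en-1-yl]oxy}trimethylsilane F5, which is isolated. A Mukaiyama aldol reaction of F5 with aqueous formaldehyde and Sc(OTf)3 in THF gives the hydroxymethyl ketone, and the route comes back at 5.

**Further compounds**
F1 | step 4 | tert-butyl (2E)-2-[(acetyloxy)methyl]-5-[(1R)-1-methyl-2-methylidene-3-oxocyclohexyl]pent-2-enoate | C=C1C(=O)CCC[C@]1(C)CC/C=C(\COC(C)=O)C(=O)OC(C)(C)C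
F2 | step 2 | 3-[(1R)-2-(hydroxymethyl)-1-methyl-3-oxocyclohexyl]propanal | O=C1CCC[C@](C)(CCC=O)C1CO
F3 | step 2 | tert-butyl 3-hydroxy-5-[(1R)-2-(hydroxymethyl)-1-methyl-3-oxocyclohexyl]-2-methylidenepentanoate | O=C1CCC[C@](C)(CCC(O)C(=C)C(=O)OC(C)(C)C)C1CO
F4 | step 2 | tert-butyl (2Z)-2-(bromomethyl)-5-[(1R)-2-(bromomethyl)-1-methyl-3-oxocyclohexyl]pent-2-enoate | O=C1CCC[C@](C)(CC/C=C(\CBr)C(=O)OC(C)(C)C)C1CBr
F5 | step 1 | {[(3R)-3-(but-3-en-1-yl)-3-methylcyclohex-1-en-1-yl]oxy}trimethylsilane | C[Si](C)(C)OC1=C[C@@](C)(CCC=C)CCC1
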